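**Plan**

- Retrosynthesis: the C1–C2 bond of the cyclopentene is cut first (C2 becomes a one-carbon carbene unit, C1 the CH2 of an ethyl group, C3 a ketone). The styryl–alkenyl bond of the side chain is cut next, leaving a propynyl group on C5. Last, the C4–C5 and C3a–C7a bonds of the cyclohexene are cut (Diels–Alder), with C3 and C1 joined through a temporary ester oxygen.
- Forward: a lactate-derived dienynol is esterified with a mesaconate half ester, and an ester-tethered intramolecular Diels–Alder reaction builds the cyclohexene together with a temporary trans-fused γ-lactone. EtLi opens the lactone to the C3 ethyl ketone and the tether oxygen is removed from C1. The cyclopentene is then closed, the side chain is completed and the ester is cleaved.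
- Enabling feature: on the cyclohexene ring (C3a–C4–C5–C6–C7–C7a) the C3a propanoyl and C7a ethyl groups are trans-vicinal. The ethyl CH2 (future C1) therefore lies five atoms from the carbene carbon (future C2) generated on C3, and 1,5 C–H insertion gives the ring C1–C2–C3–C3a–C7a with the C2=C3 alkene in place.
- Stereochemistry: the (S)-carbinol of ethyl (S)-lactate fixes the diene face through 1,3-allylic strain with the C7 methyl. The alkene geometries and the endo ester then set C3a, C4, C5 and C7a; C1 is set in the key step by the same strain element; the side-chain geometry comes from syn hydrozirconation and a stereoretentive coupling.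

Key step: step 14

Remark: locants C1–C7a are those of the indene skeleton of the target; 1, 5, 11, 12 and 23 are taken as purchased, and the acid is carried as its methyl ester from step 8 to step 16.

**Step 1**
Reactants: 1 ethyl (2S)-2-hydroxypropanoate (ethyl (S)-lactate)
Product: 2 ethyl (2S)-2-[(tert-butyldimethylsilyl)oxy]propanoate
Conditions: TBSCl, imidazole, DMF, rt
Reagents that add atoms: tert-butyldimethylsilyl chloride, CC(C)(C)[Si](C)(C)Cl
Why: Standard silyl ether protection of the secondary alcohol, which does not touch the stereocentre.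

**Step 2**
Reactants: 2 ethyl (2S)-2-[(tert-butyldimethylsilyl)oxy]propanoate
Product: 4 (2S)-2-[(tert-butyldimethylsilyl)oxy]propanal, via aluminium hemiacetal 3 (not isolated)
Conditions: i-Bu2AlH (1.05 equiv), CH2Cl2, −78 °C; aq. potassium sodium tartrate
Reagents that add atoms: none
Why: Partial ester reduction stops at the tetrahedral aluminium hemiacetal at low temperature, and the α-silyloxy aldehyde released on work-up is configurationally stable if used at once.

**Step 3**
Reactants: 4 (2S)-2-[(tert-butyldimethylsilyl)oxy]propanal; 5 2-(triphenyl-λ5-phosphanylidene)propanal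
Product: 6 (2E,4S)-4-[(tert-butyldimethylsilyl)oxy]-2-methylpent-2-enal
Conditions: toluene, 80 °C
Reagents that add atoms: none
Why: Wittig olefination with a stabilised formyl ylide should give the (E)-trisubstituted enal, with the carbinol carbon trans to the formyl group.

**Step 4**
Reactants: 6 (2E,4S)-4-[(tert-butyldimethylsilyl)oxy]-2-methylpent-2-enal
Product: 7 tert-butyl{[(2S,3E)-6,6-dibromo-4-methylhexa-3,5-dien-2-yl]oxy}dimethylsilane
Conditions: CBr4, PPh3, Et3N, CH2Cl2, 0 °C
Reagents that add atoms: carbon tetrabromide, BrC(Br)(Br)Br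
Why: Ramirez dibromo-olefination (first stage of the Corey–Fuchs sequence) converts the aldehyde into the 1,1-dibromoalkene under buffered conditions that spare the silyl ether.

**Step 5**
Reactants: 7 tert-butyl{[(2S,3E)-6,6-dibromo-4-methylhexa-3,5-dien-2-yl]oxy}dimethylsilane
Product: 8 tert-butyl{[(2S,3E,5Z)-6-bromo-4-methylnona-3,5-dien-7-yn-2-yl]oxy}dimethylsilane
Conditions: MeC≡CMgBr, ZnBr2, THF, 0 °C; then 7, PdCl2(DPEphos) (5 mol %), 0 °C to rt
Reagents that add atoms: 1-propynylmagnesium bromide, CC#C[Mg]Br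
Why: Negishi coupling of a 1,1-dibromoalkene takes place first at the less hindered bromide trans to the carbon chain, which places the propynyl group trans to the diene chain.

**Step 6**
Reactants: 8 tert-butyl{[(2S,3E,5Z)-6-bromo-4-methylnona-3,5-dien-7-yn-2-yl]oxy}dimethylsilane
Product: 9 tert-butyl{[(2S,3E,5E)-6-ethyl-4-methylnona-3,5-dien-7-yn-2-yl]oxy}dimethylsilane
Conditions: Et2Zn, Pd(P(t-Bu)3)2 (3 mol %), THF, rt
Reagents that add atoms: diethylzinc, CC[Zn]CC
Why: A second Negishi coupling with a bulky trialkylphosphine catalyst should replace the remaining bromide with retention of geometry, leaving the ethyl group cis to the diene chain.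

**Step 7**
Reactants: 9 tert-butyl{[(2S,3E,5E)-6-ethyl-4-methylnona-3,5-dien-7-yn-2-yl]oxy}dimethylsilane
Product: 10 (2S,3E,5E)-6-ethyl-4-methylnona-3,5-dien-7-yn-2-ol
Conditions: Bu4NF, THF, 0 °C
Reagents that add atoms: none
Why: Fluoride-induced Si–O cleavage (silyl ether deprotection) frees the allylic alcohol under non-acidic conditions, so the dienyl carbinol is not ionised.

**Step 8**
Reactants: 11 glyoxylic acid monohydrate (2,2-dihydroxyacetic acid); 12 methyl 2-(triphenyl-λ5-phosphanylidene)propanoate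
Product: 13 (2E)-4-methoxy-3-methyl-4-oxobut-2-enoic acid
Conditions: CH2Cl2, rt; extraction into aq. NaHCO3, then acidification
Reagents that add atoms: none
Why: Wittig olefination of the aldehyde with a stabilised ylide should give the (E)-alkene (mesaconate pattern) with the free acid on the CH= carbon and the methyl ester on the methyl-bearing carbon.

**Step 9**
Reactants: 10 (2S,3E,5E)-6-ethyl-4-methylnona-3,5-dien-7-yn-2-ol; 13 (2E)-4-methoxy-3-methyl-4-oxobut-2-enoic acid
Product: 14 4-[(2S,3E,5E)-6-ethyl-4-methylnona-3,5-dien-7-yn-2-yl] 1-methyl (2E)-2-methylbut-2-enedioate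
Conditions: DCC, DMAP (cat.), CH2Cl2, 0 °C to rt
Reagents that add atoms: none
Why: Steglich esterification acylates the alcohol oxygen, so the carbinol configuration is retained and the dienophile geometry is not disturbed.

**Step 10**
Reactants: 14 4-[(2S,3E,5E)-6-ethyl-4-methylnona-3,5-dien-7-yn-2-yl] 1-methyl (2E)-2-methylbut-2-enedioate
Product: 15 methyl (3S,3aS,6R,7R,7aS)-6-ethyl-3,4,7-trimethyl-1-oxo-6-(prop-1-yn-1-yl)-1,3,3a,6,7,7a-hexahydro-2-benzofuran-7-carboxylate (trans-fused γ-lactone)
Conditions: toluene (0.01 M), BHT, 130 °C, sealed tube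
Reagents that add atoms: none
Why: Thermal type 1 intramolecular Diels–Alder reaction of an ester-tethered nona-1,3,8-triene with a doubly activated (E)-dienophile, in which suprafacial addition turns the (E)-dienophile and (E,E)-diene geometries into the relative configuration of C3a, C4, C5 and C7a, the terminal methyl ester sits endo so that the tether is exo and the lactone trans-fused, and the (S)-carbinol, whose hydrogen eclipses the C7 methyl to avoid 1,3-allylic strain, lets the tether oxygen reach only one diene face.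

**Step 11**
Reactants: 15 the trans-fused γ-lactone
Product: 17 methyl (1R,2R,5S,6S)-2-ethyl-5-[(1S)-1-hydroxyethyl]-1,4-dimethyl-6-propanoyl-2-(prop-1-yn-1-yl)cyclohex-3-ene-1-carboxylate, via lithium hemiketalate 16 (not isolated)
Conditions: EtLi (1.05 equiv), THF, −78 °C; AcOH (1 equiv), −78 °C
Reagents that add atoms: ethyllithium, [Li]CC
Why: Organolithium mono-addition to the strained lactone carbonyl gives a tetrahedral lithium hemiketalate that should persist at −78 °C and open to the ethyl ketone only on quench, while the methyl ester on the quaternary carbon is too hindered to react.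

**Step 12**
Reactants: 17 the hydroxy ketone
Product: 18 methyl (1R,2R,5S,6S)-2-ethyl-5-[(1S)-1-(1H-imidazole-1-carbothioyloxy)ethyl]-1,4-dimethyl-6-propanoyl-2-(prop-1-yn-1-yl)cyclohex-3-ene-1-carboxylate
Conditions: 1,1'-thiocarbonyldiimidazole, DMAP (cat.), ClCH2CH2Cl, 70 °C
Reagents that add atoms: 1,1'-thiocarbonyldiimidazole, S=C(n1ccnc1)n1ccnc1
Why: Thioacylation of the secondary alcohol (first stage of a Barton–McCombie deoxygenation) proceeds under neutral conditions that do not epimerise the ketone α-carbon.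

**Step 13**
Reactants: 18 the imidazole-1-carbothioate
Product: 19 methyl (1R,2R,5S,6S)-2,5-diethyl-1,4-dimethyl-6-propanoyl-2-(prop-1-yn-1-yl)cyclohex-3-ene-1-carboxylate
Conditions: Bu3SnH (0.2 M), AIBN (cat.), toluene, 100 °C
Reagents that add atoms: none
Why: Barton–McCombie radical deoxygenation removes the tether oxygen, the secondary radical being reduced by the tin hydride faster than it can add to the internal alkyne or the ring alkene.

**Step 14**
Reactants: 19 the ethyl ketone
Product: 22 methyl (1R,3aR,4R,5R,7aS)-3,5-diethyl-1,4,7-trimethyl-5-(prop-1-yn-1-yl)-3a,4,5,7a-tetrahydro-1H-indene-4-carboxylate, via diazoalkene 20 (not isolated), via alkylidene carbene 21 (not isolated)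
Conditions: Me3SiCHN2, n-BuLi, THF, −78 °C; then 19, −78 °C to rt
Reagents that add atoms: (trimethylsilyl)diazomethane, C[Si](C)(C)C=[N+]=[N-]
Why: Lithiated (trimethylsilyl)diazomethane adds to the C3 ketone, Peterson-type loss of Me3SiOLi gives diazoalkene 20, and loss of N2 gives alkylidene carbene 21, whose carbene carbon (C2) inserts in a concerted way into a C–H bond of the C7a ethyl CH2 (C1); the closest known reaction type is the alkylidene carbene 1,5 C–H insertion used for cyclopentene annulation of ketones. The ring C1–C2–C3–C3a–C7a is closed by 1,5 insertion through a five-membered cyclic transition state, and the carbene carbon becomes the vinylic CH, so the C2=C3 alkene appears in its final position without regiochemical ambiguity. The ring fusion is trans because the propanoyl and ethyl groups of 19 are already trans on the cyclohexene and C3a and C7a are not touched. The new stereocentre C1 depends on which diastereotopic methylene hydrogen reacts: the transition state that keeps the terminal methyl pseudo-equatorial and turned away from the C7 methyl (peri-type 1,3-allylic strain) leads to the required (1R) centre. The step needs site selectivity, and the substrate should secure it because the only other C–H bonds five atoms from the carbene are those of the C4 methyl (primary, much less reactive than secondary), 1,2-shift is slow for dialkyl alkylidene carbenes, and neither the ring alkene nor the propynyl group can be reached without severe strain.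

**Step 15**
Reactants: 22 the propynyl bicycle; 23 [(E)-2-bromoethenyl]benzene
Product: 26 methyl (1R,3aR,4R,5S,7aS)-3,5-diethyl-1,4,7-trimethyl-5-[(1E,3E)-2-methyl-4-phenylbuta-1,3-dien-1-yl]-3a,4,5,7a-tetrahydro-1H-indene-4-carboxylate, via alkenylzirconocene chloride 24 (not isolated), via alkenylzinc chloride 25 (not isolated)
Conditions: Cp2Zr(H)Cl (2 equiv), THF, 40 °C; then ZnCl2, 23, Pd(PPh3)4 (5 mol %), rt
Reagents that add atoms: none
Why: Syn hydrozirconation of the internal alkyne places zirconium on the methyl-bearing carbon remote from the quaternary C5, and Zr-to-Zn transmetalation followed by Negishi coupling proceeds with retention at both alkenyl partners to give the (1E,3E)-diene, the trisubstituted ring alkenes being inert to the hydride.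

**Step 16**
Reactants: 26 the methyl ester
Product: 28 (1R,3aR,4R,5S,7aS)-3,5-diethyl-1,4,7-trimethyl-5-[(1E,3E)-2-methyl-4-phenylbuta-1,3-dien-1-yl]-3a,4,5,7a-tetrahydro-1H-indene-4-carboxylic acid, via sodium carboxylate 27 (not isolated)
Conditions: NaSEt (5 equiv), DMF, 90 °C; then aq. HCl
Reagents that add atoms: none
Why: Thiolate SN2 dealkylation attacks the ester methyl carbon and not the carbonyl, so the extreme hindrance around the quaternary C4 does not matter and no stereocentre or alkene is touched.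

**Compound list**

1 | ethyl (2S)-2-hydroxypropanoate | C[C@H](O)C(=O)OCC | starting material
2 | ethyl (2S)-2-[(tert-butyldimethylsilyl)oxy]propanoate | C[C@H](O[Si](C)(C)C(C)(C)C)C(=O)OCC | intermediate
3 | diisobutylaluminium hemiacetal of 2 (mixture at the acetal carbon) | C[C@H](O[Si](C)(C)C(C)(C)C)C(OCC)O[Al](CC(C)C)CC(C)C | intermediate (not isolated)
4 | (2S)-2-[(tert-butyldimethylsilyl)oxy]propanal | C[C@H](O[Si](C)(C)C(C)(C)C)C=O | intermediate
5 | 2-(triphenyl-λ5-phosphanylidene)propanal | CC(C=O)=P(c1ccccc1)(c1ccccc1)c1ccccc1 | starting material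
6 | (2E,4S)-4-[(tert-butyldimethylsilyl)oxy]-2-methylpent-2-enal | C[C@H](O[Si](C)(C)C(C)(C)C)/C=C(\C)C=O | intermediate
7 | tert-butyl{[(2S,3E)-6,6-dibromo-4-methylhexa-3,5-dien-2-yl]oxy}dimethylsilane | C[C@H](O[Si](C)(C)C(C)(C)C)/C=C(C)/C=C(Br)Br | intermediate
8 | tert-butyl{[(2S,3E,5Z)-6-bromo-4-methylnona-3,5-dien-7-yn-2-yl]oxy}dimethylsilane | C[C@H](O[Si](C)(C)C(C)(C)C)/C=C(C)/C=C(\Br)C#CC | intermediate
9 | tert-butyl{[(2S,3E,5E)-6-ethyl-4-methylnona-3,5-dien-7-yn-2-yl]oxy}dimethylsilane | C[C@H](O[Si](C)(C)C(C)(C)C)/C=C(C)/C=C(\CC)C#CC | intermediate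
10 | (2S,3E,5E)-6-ethyl-4-methylnona-3,5-dien-7-yn-2-ol | C[C@H](O)/C=C(C)/C=C(\CC)C#CC | intermediate
11 | glyoxylic acid monohydrate (2,2-dihydroxyacetic acid) | OC(O)C(=O)O | starting material
12 | methyl 2-(triphenyl-λ5-phosphanylidene)propanoate | COC(=O)C(C)=P(c1ccccc1)(c1ccccc1)c1ccccc1 | starting material
13 | (2E)-4-methoxy-3-methyl-4-oxobut-2-enoic acid | COC(=O)/C(C)=C/C(=O)O | intermediate
14 | 4-[(2S,3E,5E)-6-ethyl-4-methylnona-3,5-dien-7-yn-2-yl] 1-methyl (2E)-2-methylbut-2-enedioate | C[C@H](OC(=O)/C=C(\C)C(=O)OC)/C=C(C)/C=C(\CC)C#CC | intermediate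
15 | methyl (3S,3aS,6R,7R,7aS)-6-ethyl-3,4,7-trimethyl-1-oxo-6-(prop-1-yn-1-yl)-1,3,3a,6,7,7a-hexahydro-2-benzofuran-7-carboxylate | O=C1O[C@@H](C)[C@@H]2C(C)=C[C@@](C#CC)(CC)[C@](C)(C(=O)OC)[C@@H]12 | intermediate
16 | lithium hemiketalate from EtLi addition to 15 (mixture at the hemiketal carbon) | CCC1([O-])O[C@@H](C)[C@@H]2C(C)=C[C@@](C#CC)(CC)[C@](C)(C(=O)OC)[C@@H]12.[Li+] | intermediate (not isolated)
17 | methyl (1R,2R,5S,6S)-2-ethyl-5-[(1S)-1-hydroxyethyl]-1,4-dimethyl-6-propanoyl-2-(prop-1-yn-1-yl)cyclohex-3-ene-1-carboxylate | C[C@H](O)[C@@H]2C(C)=C[C@@](C#CC)(CC)[C@](C)(C(=O)OC)[C@H]2C(=O)CC | intermediate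
18 | methyl (1R,2R,5S,6S)-2-ethyl-5-[(1S)-1-(1H-imidazole-1-carbothioyloxy)ethyl]-1,4-dimethyl-6-propanoyl-2-(prop-1-yn-1-yl)cyclohex-3-ene-1-carboxylate | C[C@H](OC(=S)n1ccnc1)[C@@H]2C(C)=C[C@@](C#CC)(CC)[C@](C)(C(=O)OC)[C@H]2C(=O)CC | intermediate
19 | methyl (1R,2R,5S,6S)-2,5-diethyl-1,4-dimethyl-6-propanoyl-2-(prop-1-yn-1-yl)cyclohex-3-ene-1-carboxylate | CC[C@@H]2C(C)=C[C@@](C#CC)(CC)[C@](C)(C(=O)OC)[C@H]2C(=O)CC | intermediate
20 | methyl (1R,2R,5S,6R)-6-(1-diazobut-1-en-2-yl)-2,5-diethyl-1,4-dimethyl-2-(prop-1-yn-1-yl)cyclohex-3-ene-1-carboxylate | CC[C@@H]2C(C)=C[C@@](C#CC)(CC)[C@](C)(C(=O)OC)[C@H]2C(CC)=C=[N+]=[N-] | intermediate (not isolated)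
21 | alkylidene carbene from 20 (but-1-en-1-ylidene attached through its C2 to the ring) | CC[C@@H]2C(C)=C[C@@](C#CC)(CC)[C@](C)(C(=O)OC)[C@H]2C(CC)=[C] | intermediate (not isolated)
22 | methyl (1R,3aR,4R,5R,7aS)-3,5-diethyl-1,4,7-trimethyl-5-(prop-1-yn-1-yl)-3a,4,5,7a-tetrahydro-1H-indene-4-carboxylate | CCC1=C[C@@H](C)[C@@H]2C(C)=C[C@@](C#CC)(CC)[C@](C)(C(=O)OC)[C@@H]12 | intermediate
23 | [(E)-2-bromoethenyl]benzene | Br/C=C/c1ccccc1 | starting material
24 | (E)-alkenylzirconocene chloride from 22 (Zr on the methyl-bearing alkene carbon) | CCC1=C[C@@H](C)[C@@H]2C(C)=C[C@@](/C=C(C)/[Zr](Cl)(C3C=CC=C3)C3C=CC=C3)(CC)[C@](C)(C(=O)OC)[C@@H]12 | intermediate (not isolated)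
25 | (E)-alkenylzinc chloride from 24 | CCC1=C[C@@H](C)[C@@H]2C(C)=C[C@@](/C=C(C)/[Zn]Cl)(CC)[C@](C)(C(=O)OC)[C@@H]12 | intermediate (not isolated)
26 | methyl (1R,3aR,4R,5S,7aS)-3,5-diethyl-1,4,7-trimethyl-5-[(1E,3E)-2-methyl-4-phenylbuta-1,3-dien-1-yl]-3a,4,5,7a-tetrahydro-1H-indene-4-carboxylate | CCC1=C[C@@H](C)[C@@H]2C(C)=C[C@@](/C=C(C)/C=C/c3ccccc3)(CC)[C@](C)(C(=O)OC)[C@@H]12 | intermediate
27 | sodium salt of 28 | CCC1=C[C@@H](C)[C@@H]2C(C)=C[C@@](/C=C(C)/C=C/c3ccccc3)(CC)[C@](C)(C(=O)[O-])[C@@H]12.[Na+] | intermediate (not isolated)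
28 | (1R,3aR,4R,5S,7aS)-3,5-diethyl-1,4,7-trimethyl-5-[(1E,3E)-2-methyl-4-phenylbuta-1,3-dien-1-yl]-3a,4,5,7a-tetrahydro-1H-indene-4-carboxylic acid | CCC1=C[C@@H](C)[C@@H]2C(C)=C[C@@](/C=C(C)/C=C/c3ccccc3)(CC)[C@](C)(C(=O)O)[C@@H]12 | target

**Step count**

Total: 16 steps. Longest linear sequence: 15 steps (steps 1–7 and 9–16); step 8 is a one-step side branch.

**Steps most likely to fail**

Step 14. The risks are competing insertion into the C4 methyl C–H bonds, 1,2-shift of the carbene to an alkyne, enolisation of the hindered ketone by the basic reagent, and poor discrimination between the two methylene hydrogens. The fallback sets out from 17 and comes back at 22; it keeps the C1 oxygen and makes the bond by a stereospecific anionic closure. Appel iodination of 17 (PPh3, I2, imidazole) inverts C1 and gives methyl (1R,2R,5S,6S)-2-ethyl-5-[(1R)-1-iodoethyl]-1,4-dimethyl-6-propanoyl-2-(prop-1-yn-1-yl)cyclohex-3-ene-1-carboxylate F1. Addition of LiCH2SO2Ph to the ketone at −78 °C gives the β-hydroxy sulfone F2 as its lithium alkoxide. LiN(i-Pr)2 then forms the α-sulfonyl carbanion, which displaces iodide in a 5-exo-tet SN2 closure; this second inversion restores the required C1 configuration. Trapping the tertiary alkoxide with PhCOCl gives the benzoyloxy sulfone F3. Julia-type reductive elimination with SmI2 removes benzoate and sulfinate and leaves the C2=C3 alkene, which is 22.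

Step 10. The risks are a slow cycloaddition, because two fully substituted carbons must be joined through an ester tether that disfavours the reactive conformation, and endo/exo leakage to the cis-fused lactone.

Step 11. The risk is that the strained tetrahedral adduct collapses early to the ketone and takes up a second ethyllithium, or that the lactone is enolised at C3a. The fallback sets out from 15 and comes back at 19; the acyl group is held as an N-methoxy-N-methylamide until the ethyl group is introduced last. Me(MeO)NH·HCl with AlMe3 opens 15 to the hydroxy amide F4. Thioacylation as in step 12 gives F5, and Bu3SnH with AIBN gives the deoxygenated amide F6. EtMgBr then forms a stable chelate that releases 19 on work-up.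

**Further compounds**

F1 | step 14 | methyl (1R,2R,5S,6S)-2-ethyl-5-[(1R)-1-iodoethyl]-1,4-dimethyl-6-propanoyl-2-(prop-1-yn-1-yl)cyclohex-3-ene-1-carboxylate | C[C@@H](I)[C@@H]2C(C)=C[C@@](C#CC)(CC)[C@](C)(C(=O)OC)[C@H]2C(=O)CC
F2 | step 14 | methyl (1R,2R,5S,6S)-2-ethyl-6-[2-hydroxy-1-(phenylsulfonyl)butan-2-yl]-5-[(1R)-1-iodoethyl]-1,4-dimethyl-2-(prop-1-yn-1-yl)cyclohex-3-ene-1-carboxylate (mixture at the carbinol carbon) | C[C@@H](I)[C@@H]2C(C)=C[C@@](C#CC)(CC)[C@](C)(C(=O)OC)[C@H]2C(O)(CC)CS(=O)(=O)c1ccccc1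
F3 | step 14 | methyl 3-(benzoyloxy)-3,5-diethyl-1,4,7-trimethyl-2-(phenylsulfonyl)-5-(prop-1-yn-1-yl)-2,3,3a,4,5,7a-hexahydro-1H-indene-4-carboxylate (C1, C3a, C4, C5, C7a as in 22; mixture at C2 and C3) | CCC1(OC(=O)c3ccccc3)C(S(=O)(=O)c3ccccc3)[C@@H](C)[C@@H]2C(C)=C[C@@](C#CC)(CC)[C@](C)(C(=O)OC)[C@@H]12
F4 | step 11 | methyl (1R,2R,5S,6S)-2-ethyl-5-[(1S)-1-hydroxyethyl]-6-[methoxy(methyl)carbamoyl]-1,4-dimethyl-2-(prop-1-yn-1-yl)cyclohex-3-ene-1-carboxylate | C[C@H](O)[C@@H]2C(C)=C[C@@](C#CC)(CC)[C@](C)(C(=O)OC)[C@H]2C(=O)N(C)OC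
F5 | step 11 | methyl (1R,2R,5S,6S)-2-ethyl-5-[(1S)-1-(1H-imidazole-1-carbothioyloxy)ethyl]-6-[methoxy(methyl)carbamoyl]-1,4-dimethyl-2-(prop-1-yn-1-yl)cyclohex-3-ene-1-carboxylate | C[C@H](OC(=S)n1ccnc1)[C@@H]2C(C)=C[C@@](C#CC)(CC)[C@](C)(C(=O)OC)[C@H]2C(=O)N(C)OC
F6 | step 11 | methyl (1R,2R,5S,6S)-2,5-diethyl-6-[methoxy(methyl)carbamoyl]-1,4-dimethyl-2-(prop-1-yn-1-yl)cyclohex-3-ene-1-carboxylate | CC[C@@H]2C(C)=C[C@@](C#CC)(CC)[C@](C)(C(=O)OC)[C@H]2C(=O)N(C)OC
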